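## Structural features

The target is a 5-alkylresorcinol. Ring A is a benzene ring with two free phenols at positions 3 and 5 and an unbranched thirteen-carbon chain attached at position 1 through the benzylic methylene C1. C2 carries the acetoxy group and is the only stereocentre. It is R (O > C1 > C3 > H) and has no stereogenic neighbour, so its configuration has to come from a reagent or a catalyst. C3 to C7 are five methylenes leading to the dialkyl ketone C8, which bears an n-pentyl group (C9 to C13). The fragile groups are the secondary acetate (base-labile, and homobenzylic, so able to eliminate towards C1), the electron-rich phenols and the ketone, which must be masked from any organometallic reagent. The difficulty is twofold: C2 is flanked by two methylene groups of nearly equal size, so reduction of a C2 ketone would discriminate poorly, and one aliphatic oxygen must end up acetylated while two phenolic oxygens stay free. The key step uses the fact that aryl–C1–C2(O)–C3 is an aryl group, a two-carbon vinyl unit and an alkyl chain around one heteroatom-bearing carbon, with a C2–B bond as a configurationally stable stand-in for C2–O.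

## Logic of the disconnections

14 to 13: the two phenolic O–H bonds are traced back to O–benzyl bonds. The phenols are released last, under neutral hydrogenolysis, so nothing basic or Lewis acidic touches the acetate once it is in place. Benzyl ethers replace methyl ethers because a boron tribromide demethylation next to a carbinol or acetate and a ketone would be hazardous and would force a peracetylation and partial deacetylation detour. The forward step must spare the ketone and the C2–O bond, which is homobenzylic and not benzylic.

13 to 12: the acetyl C–O bond at C2 is cut. With both phenols masked, the C2 hydroxyl of 12 is the only acylable group, so no selectivity between aliphatic and aromatic oxygen is needed.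

12 to 10 (through 11): the C8 carbonyl is traced to its dioxolane and the C2–O bond to a C2–B bond. Both changes are functional-group interconversions that can be telescoped. The oxidation must proceed with retention at C2 and the acid must cleave only the ketal.

10 to 8, 5 and 7 (through 9): the C2–C3 and aryl–C1 bonds are cut together. This reduces the whole carbon skeleton to three achiral pieces and leaves C2 to a chiral palladium catalyst. The forward step needs a halide-tolerant, cationic palladium pathway, a leaving group on the arene that does not coordinate (hence the triflate 7) and a ketone that survives a Grignard reagent (hence the ketal in 5).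

7 to 6: the S–O bond is cut, a one-step sulfonylation of a purchasable phenol.

5 to 4 to 3: the C–Mg bond is traced to a C–Br bond and the ketal C–O bonds to the ketone. The ketal must be in place before magnesium insertion, and the primary bromide must survive ketalisation.

3 to 1 and 2: the C8–C9 bond is cut between an acyl chloride and a pentyl nucleophile. This gives the eleven-carbon bromo ketone in one step, provided the forward reaction stops at the ketone and leaves the C–Br bond alone.

## Other disconnections considered

Alternative 1: The cut runs through ring A, between the aromatic carbon that carries a later-excised carboxyl group and the aromatic carbon that carries the side chain. This unravels the arene into the acyclic trioxo ester allyl (R)-9-(tert-butyldimethylsilyloxy)-15,15-(ethylenedioxy)-3,5,7-trioxoicosanoate A2.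
- Forward key step: with a mild carbonate base and then acid, the doubly activated C2 methylene of A2 would add to its C7 ketone. Loss of water and enolisation would give the resorcylate allyl (R)-2-[2-(tert-butyldimethylsilyloxy)-8,8-(ethylenedioxy)tridecyl]-4,6-dihydroxybenzoate A1.
- In its favour: the 1,3-dioxygenated ring and the ring-to-chain bond arise in one biomimetic operation from non-aromatic material. The key step needs no enantioselective catalysis, because the carbinol centre of A2 would be brought in beforehand from an enantioenriched β-silyloxy ester. On reliance on well-established enantioselective chemistry it is the equal of the chosen plan.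
- Against it: A2 is a highly enolisable polycarbonyl compound that would need successive Claisen-type acylations of polyanions. Its silyloxy group sits β to the C7 ketone and could be expelled by an E1cB pathway under the cyclisation base. Claisen-type closure or O-cyclisation to a pyranone could compete with the aldol. A1 still has to lose the allyl ester, carbon dioxide, the silyl group and the ketal, and the aliphatic hydroxyl would then have to be acetylated beside two free phenols.
- Comparison: structurally it builds ring A, which the chosen plan simply buys. Mechanistically it replaces a catalyst-controlled metallate shift by a carbonyl condensation whose regiochemistry is harder to steer. In step economy the way to A2 and the way on from A1 should make it clearly longer than the eight steps chosen.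

Alternative 2: The C2–C8 segment is read as a seven-membered carbocycle. The C2–O bond of the lactone (R)-8-(3,5-dimethoxybenzyl)oxocan-2-one A3 is traced back to racemic 2-(3,5-dimethoxybenzyl)cycloheptan-1-one A4.
- Forward key step: a Baeyer–Villiger monooxygenase, with its reduced nicotinamide cofactor and molecular oxygen, would oxidise one enantiomer of A4. The enzyme-bound flavin hydroperoxide adds to the carbonyl and the more substituted, benzyl-bearing carbon migrates with retention to give A3. The lactone carbonyl of A3 is C8, so ring opening to an N-methoxy-N-methylamide and addition of a pentyl organometallic reagent would complete the hydroxy ketone skeleton.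
- In its favour: A4 is about two steps from cheap materials. The oxygen enters regioselectively, and C2–OH and C8 arrive already differentiated in A3, so no ketal is needed. No precious metal or chiral ligand is used. The step count would be comparable to, perhaps one lower than, the chosen plan. On these points it is equal or better.
- Against it: acceptance of a seven-membered ketone such as A4, with its bulky arylmethyl group, by an available enzyme is uncertain and would need screening. A kinetic resolution uses at most half of A4 unless its α-centre can be racemised in situ. The methyl ethers of A3 would bring back a late boron tribromide demethylation, so benzyl ethers would have to be substituted.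
- Comparison: structurally the chain comes from a ring, where the chosen plan uses an open-chain Grignard reagent. Mechanistically an enzyme discriminates between enantiomers of a substrate, whereas the chosen plan selects a face of a prochiral alkene and uses all the material. Step economy is about equal.

Alternative 3: Both C–C bonds at C8 (C7–C8 and C8–C9) are cut, with the ketone carbon as a dithiane acyl-anion equivalent.
- Forward key step: 1,3-dithiane A7 would be lithiated and alkylated with 1-bromopentane A8 to give 2-pentyl-1,3-dithiane A9. In the same flask A9 would be lithiated and alkylated with the primary iodide (R)-{[1-(3,5-bis(benzyloxy)phenyl)-7-iodoheptan-2-yl]oxy}(tert-butyl)dimethylsilane A6. The product would be 2-pentyl-2-[(R)-7-[3,5-bis(benzyloxy)phenyl]-6-(tert-butyldimethylsilyloxy)heptyl]-1,3-dithiane A5, a Corey–Seebach double alkylation.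
- In its favour: carbanion alkylations are dependable, the ketone arrives masked in A5, and there is no transition-metal catalyst or halide sensitivity. A7 and A8 are cheap bulk chemicals. In robustness of the key step it is the better plan. The benzyl ether protection of A5 equals that of the chosen plan.
- Against it: the step sets no stereocentre. A6 would need its own enantioselective synthesis, which has to solve the same aryl–C1–C2(O)–C3 problem. Lithiation of A9 is slower than that of A7, and A6 could eliminate under the basic conditions. Unmasking the dithiane of A5 needs oxidative or thiophilic reagents beside an electron-rich arene, and sulfur must be gone before any hydrogenolysis.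
- Comparison: structurally it joins the chain at C8, far from the stereocentre, while the chosen plan joins three pieces at the stereocentre. Mechanistically it is umpolung alkylation against a metal-induced metallate shift. In step economy it is longer, since making A6 alone would match the chosen route up to its key step.

Key step: step 5

Assumption: the (Rp,Rp) antipode of the ferrocenyl bisphosphine (with (S)-aminobenzyl arms) is taken to give the R boronic ester 10; if the sense of induction is the opposite, the mirror-image ligand is used and nothing else changes.

Assumption: 3,5-bis(benzyloxy)phenol 6 is treated as a purchasable compound.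

## Route

Step 1
Reactants: 1 6-bromohexanoyl chloride; 2 pentylmagnesium bromide
Product: 3 1-bromoundecan-6-one
Conditions: Fe(acac)3 (3 mol%), THF, −78 °C, slow addition of 2 (1.05 equiv); aq NH4Cl
Reagents that add atoms: none
Why: Iron-catalysed acylation of a Grignard reagent (acyl cross-coupling): a low-valent iron species formed from Fe(acac)3 and 2 should react with the C–Cl bond of 1 much faster than 2 adds to the ketone or attacks the primary C–Br bond at −78 °C, so the reaction should stop at 3.

Step 2
Reactants: 3 1-bromoundecan-6-one
Product: 4 2-(5-bromopentyl)-2-pentyl-1,3-dioxolane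
Conditions: HOCH2CH2OH (3 equiv), p-TsOH·H2O (5 mol%), toluene, reflux, Dean–Stark
Reagents that add atoms: ethylene glycol, OCCO
Why: Acid-catalysed ketalisation driven by azeotropic removal of water; the ketone is masked before magnesium insertion and the primary bromide is inert to these conditions.

Step 3
Reactants: 4 2-(5-bromopentyl)-2-pentyl-1,3-dioxolane
Product: 5 [5-(2-pentyl-1,3-dioxolan-2-yl)pentyl]magnesium bromide (titrated THF solution, used directly)
Conditions: Mg turnings (1.5 equiv), BrCH2CH2Br (cat.), THF, 25–40 °C, slow addition
Reagents that add atoms: magnesium, [Mg]
Why: Grignard formation by magnesium insertion into a primary alkyl bromide; the remote dioxolane is inert to the reagent, and slow addition at high dilution should limit Wurtz coupling.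

Step 4
Reactants: 6 3,5-bis(benzyloxy)phenol
Product: 7 3,5-bis(benzyloxy)phenyl trifluoromethanesulfonate
Conditions: Tf2O (1.1 equiv), pyridine (2 equiv), CH2Cl2, 0 °C
Reagents that add atoms: trifluoromethanesulfonic anhydride, O=S(=O)(OS(=O)(=O)C(F)(F)F)C(F)(F)F
Why: O-Sulfonylation of a phenol; the benzyl ethers are inert, and the triflate is the non-coordinating leaving group needed for a cationic arylpalladium intermediate.

Step 5
Reactants: 8 vinylboronic acid pinacol ester; 5 [5-(2-pentyl-1,3-dioxolan-2-yl)pentyl]magnesium bromide; 7 3,5-bis(benzyloxy)phenyl trifluoromethanesulfonate
Product: 10 (R)-2-[1-[3,5-bis(benzyloxy)phenyl]-7-(2-pentyl-1,3-dioxolan-2-yl)heptan-2-yl]-4,4,5,5-tetramethyl-1,3,2-dioxaborolane, via vinyl boronate ate complex 9 (not isolated)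
Conditions: 8, NaOTf (2 equiv), THF, 0 °C, then 5 (1.0 equiv), rt; then Pd(OAc)2 (2 mol%), (Rp,Rp)-1,1′-bis[bis(3,5-dimethylphenyl)phosphino]-2,2′-bis[(S)-α-(dimethylamino)benzyl]ferrocene (MandyPhos-type ligand, 2.4 mol%), 7 (1.1 equiv), THF/DMSO, 40 °C
Reagents that add atoms: none
Why: Addition of 5 to the vacant orbital on boron in 8 gives the four-coordinate vinyl boronate 9, with NaOTf assisting the transfer and removing bromide as NaBr. Zerovalent palladium bearing the chiral bisphosphine inserts into the C–O bond of 7; because triflate does not coordinate, the resulting aryl complex of divalent palladium is cationic and binds the vinyl group of 9. The metal then induces a 1,2-metallate shift in which the alkyl chain migrates from boron to C2 anti to palladium while C1 bonds to palladium, forming the C2–C3 bond and creating the stereocentre. Reductive elimination from the β-boryl alkyl(aryl)palladium species forms the aryl–C1 bond and returns zerovalent palladium. The closest known reaction type is the palladium-catalysed enantioselective conjunctive cross-coupling of vinylboron ate complexes, including Grignard-derived ones in the presence of NaOTf, with aryl triflates. No ring is closed, and the configuration at C2 is fixed only by the alkene face that the ligand–palladium fragment selects, since 9 has no other stereocentre. The step needs enantiofacial selectivity (chiral ligand), preference for the metallate shift over direct Suzuki–Miyaura transmetalation and β-hydride elimination (wide-bite-angle bisphosphine, halide-free cationic palladium, fast reductive elimination) and regioselectivity, which is inherent because only the boron-bearing carbon can accept the migrating group. The dioxolane and benzyl ethers are inert, and 10 is R because both carbon substituents at C2 outrank boron.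

Step 6
Reactants: 10 (R)-2-[1-[3,5-bis(benzyloxy)phenyl]-7-(2-pentyl-1,3-dioxolan-2-yl)heptan-2-yl]-4,4,5,5-tetramethyl-1,3,2-dioxaborolane
Product: 12 (R)-1-[3,5-bis(benzyloxy)phenyl]-2-hydroxytridecan-8-one, via dioxolane carbinol 11 (not isolated)
Conditions: NaOH (3 M aq), H2O2 (30% aq), THF, 0 °C → rt; aq Na2S2O3, extraction; crude 11 without purification in THF/2 M HCl, rt
Reagents that add atoms: hydrogen peroxide, OO; water, O
Why: Hydroperoxide oxidation of a secondary alkylboronic ester proceeds by a 1,2-shift of C2 from boron to oxygen with retention, so (R)-10 should give (R)-11; acid-catalysed ketal hydrolysis of the crude carbinol then frees the C8 ketone, and the benzyl ethers and the carbinol tolerate both stages.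

Step 7
Reactants: 12 (R)-1-[3,5-bis(benzyloxy)phenyl]-2-hydroxytridecan-8-one
Product: 13 (R)-1-[3,5-bis(benzyloxy)phenyl]-8-oxotridecan-2-yl acetate
Conditions: Ac2O (1.5 equiv), pyridine, DMAP (5 mol%), CH2Cl2, 0 °C → rt
Reagents that add atoms: acetic anhydride, CC(=O)OC(C)=O
Why: DMAP-catalysed acylation of the only free hydroxyl group; no phenol is free, so no O-selectivity is required, and the C2–O bond is not broken, so the configuration is kept.

Step 8
Reactants: 13 (R)-1-[3,5-bis(benzyloxy)phenyl]-8-oxotridecan-2-yl acetate
Product: 14 (R)-1-(3,5-dihydroxyphenyl)-8-oxotridecan-2-yl acetate (target)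
Conditions: H2 (1 atm), 10% Pd/C, EtOAc, rt
Reagents that add atoms: none
Why: Hydrogenolysis of aryl benzyl ethers under neutral conditions; the dialkyl ketone, the acetate and the homobenzylic C2–O bond should survive at 1 atm and room temperature.

## Compound list

1 | 6-bromohexanoyl chloride | ClC(=O)CCCCCBr | starting material
2 | pentylmagnesium bromide | CCCCC[Mg]Br | starting material
3 | 1-bromoundecan-6-one | CCCCCC(=O)CCCCCBr | intermediate
4 | 2-(5-bromopentyl)-2-pentyl-1,3-dioxolane | CCCCCC1(CCCCCBr)OCCO1 | intermediate
5 | [5-(2-pentyl-1,3-dioxolan-2-yl)pentyl]magnesium bromide | CCCCCC1(CCCCC[Mg]Br)OCCO1 | intermediate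
6 | 3,5-bis(benzyloxy)phenol | Oc1cc(OCc2ccccc2)cc(OCc2ccccc2)c1 | starting material
7 | 3,5-bis(benzyloxy)phenyl trifluoromethanesulfonate | FC(F)(F)S(=O)(=O)Oc1cc(OCc2ccccc2)cc(OCc2ccccc2)c1 | intermediate
8 | vinylboronic acid pinacol ester (4,4,5,5-tetramethyl-2-vinyl-1,3,2-dioxaborolane) | C=CB1OC(C)(C)C(C)(C)O1 | starting material
9 | bromomagnesium [5-(2-pentyl-1,3-dioxolan-2-yl)pentyl](vinyl)(pinacolato)borate (ate complex) | C=C[B-]1(CCCCCC2(CCCCC)OCCO2)OC(C)(C)C(C)(C)O1.[Mg+]Br | intermediate (not isolated)
10 | (R)-2-[1-[3,5-bis(benzyloxy)phenyl]-7-(2-pentyl-1,3-dioxolan-2-yl)heptan-2-yl]-4,4,5,5-tetramethyl-1,3,2-dioxaborolane | CCCCCC1(CCCCC[C@H](Cc2cc(OCc3ccccc3)cc(OCc3ccccc3)c2)B4OC(C)(C)C(C)(C)O4)OCCO1 | intermediate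
11 | (R)-1-[3,5-bis(benzyloxy)phenyl]-7-(2-pentyl-1,3-dioxolan-2-yl)heptan-2-ol | CCCCCC1(CCCCC[C@H](Cc2cc(OCc3ccccc3)cc(OCc3ccccc3)c2)O)OCCO1 | intermediate (not isolated)
12 | (R)-1-[3,5-bis(benzyloxy)phenyl]-2-hydroxytridecan-8-one | CCCCCC(=O)CCCCC[C@H](Cc1cc(OCc2ccccc2)cc(OCc2ccccc2)c1)O | intermediate
13 | (R)-1-[3,5-bis(benzyloxy)phenyl]-8-oxotridecan-2-yl acetate | CCCCCC(=O)CCCCC[C@H](Cc1cc(OCc2ccccc2)cc(OCc2ccccc2)c1)OC(C)=O | intermediate
14 | (R)-1-(3,5-dihydroxyphenyl)-8-oxotridecan-2-yl acetate | CCCCCC(=O)CCCCC[C@H](Cc1cc(O)cc(O)c1)OC(C)=O | target

## Step count and least certain steps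

Total step count: 8. Longest linear sequence: 7 (steps 1, 2, 3, 5, 6, 7 and 8); step 4 is the one-step side branch.

Step 5 (key step). Several processes could fail: incomplete transfer of the alkyl group from magnesium to boron; bromide binding to the cationic palladium centre, which would block alkene coordination; direct transmetalation of the vinyl or alkyl group, or β-hydride elimination from the alkylpalladium intermediate; and insufficient facial discrimination or the opposite sense of induction. The fallback gives up the three-component coupling for an epoxide opening. It sets out from 4 and comes back at 11. Iron-catalysed alkenylation of the primary bromide 4 with vinylmagnesium bromide (Fe(acac)3 5 mol%, TMEDA/hexamethylenetetramine, THF, 0 °C) would give 2-(hept-6-en-1-yl)-2-pentyl-1,3-dioxolane F1. Buffered epoxidation (mCPBA, NaHCO3, CH2Cl2) would give racemic 2-[5-(oxiran-2-yl)pentyl]-2-pentyl-1,3-dioxolane F2. A Jacobsen hydrolytic kinetic resolution, with the appropriate enantiomer of [N,N′-bis(3,5-di-tert-butylsalicylidene)-1,2-cyclohexanediaminato]cobalt acetate and 0.55 equiv of water, would leave (R)-2-[5-(oxiran-2-yl)pentyl]-2-pentyl-1,3-dioxolane F3, the other enantiomer being removed as its diol. Commercial 1,3-bis(benzyloxy)-5-bromobenzene F4 would be converted with magnesium in THF into 3,5-bis(benzyloxy)phenylmagnesium bromide F5. Opening of F3 at the terminal carbon with F5 (CuBr·SMe2 cat., THF, −30 °C; aq NH4Cl) leaves C2 untouched and would give 11, which then passes through the acid stage of step 6 to 12.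

Step 1. The Grignard reagent could add a second time to the ketone, or iron could mediate reduction or homocoupling at the C–Br bond. The fallback replaces catalysis by a stable chelated tetrahedral intermediate. It sets out from 1 and comes back at 3. Acylation of N,O-dimethylhydroxylamine hydrochloride with 1 (K2CO3 2.2 equiv, CH2Cl2/H2O, 0 °C) would give 6-bromo-N-methoxy-N-methylhexanamide F6. Addition of 2 to F6 (THF, 0 °C) and acidic work-up would give 3.

Step 3. Wurtz homocoupling during magnesium insertion, or a low titre of 5, would starve the key step. The fallback reverses the roles of the two boron substituents and avoids the functionalised Grignard reagent. It sets out from 4 and comes back at 10. Copper-catalysed borylation of 4 (B2pin2, CuCl, Xantphos, KOt-Bu, THF, rt) would give 2-[5-(2-pentyl-1,3-dioxolan-2-yl)pentyl]-4,4,5,5-tetramethyl-1,3,2-dioxaborolane F7. Commercial vinylmagnesium chloride would add to F7 (NaOTf, THF) to give chloromagnesium [5-(2-pentyl-1,3-dioxolan-2-yl)pentyl](vinyl)(pinacolato)borate F8. F8 would then be coupled with 7 under the catalyst of step 5 to give 10.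

Step 8. Hydrogenolysis could stall through catalyst poisoning by traces of sulfur or phosphorus carried from earlier steps, or the ketone could be partly reduced on long exposure. The fallback is a non-reductive, Lewis-acid dealkylation that makes no new intermediate. It sets out from 13 and comes back at 14: BCl3 with pentamethylbenzene as benzyl cation scavenger (CH2Cl2, −78 °C; aqueous work-up) would cleave both aryl benzyl ethers, and the ketone and acetate should tolerate this at low temperature.

## Further compounds

F1 | step 5 | 2-(hept-6-en-1-yl)-2-pentyl-1,3-dioxolane | CCCCCC1(CCCCCC=C)OCCO1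
F2 | step 5 | racemic 2-[5-(oxiran-2-yl)pentyl]-2-pentyl-1,3-dioxolane | CCCCCC1(CCCCCC2CO2)OCCO1
F3 | step 5 | (R)-2-[5-(oxiran-2-yl)pentyl]-2-pentyl-1,3-dioxolane | CCCCCC1(CCCCC[C@@H]2CO2)OCCO1
F4 | step 5 | 1,3-bis(benzyloxy)-5-bromobenzene | Brc1cc(OCc2ccccc2)cc(OCc2ccccc2)c1
F5 | step 5 | 3,5-bis(benzyloxy)phenylmagnesium bromide | Br[Mg]c1cc(OCc2ccccc2)cc(OCc2ccccc2)c1
F6 | step 1 | 6-bromo-N-methoxy-N-methylhexanamide | CON(C)C(=O)CCCCCBr
F7 | step 3 | 2-[5-(2-pentyl-1,3-dioxolan-2-yl)pentyl]-4,4,5,5-tetramethyl-1,3,2-dioxaborolane | CCCCCC1(CCCCCB2OC(C)(C)C(C)(C)O2)OCCO1
F8 | step 3 | chloromagnesium [5-(2-pentyl-1,3-dioxolan-2-yl)pentyl](vinyl)(pinacolato)borate | C=C[B-]1(CCCCCC2(CCCCC)OCCO2)OC(C)(C)C(C)(C)O1.[Mg+]Cl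
F0 | step 8 | none | none
A1 | alternative 1 | allyl (R)-2-[2-(tert-butyldimethylsilyloxy)-8,8-(ethylenedioxy)tridecyl]-4,6-dihydroxybenzoate | C=CCOC(=O)c1c(O)cc(O)cc1C[C@H](O[Si](C)(C)C(C)(C)C)CCCCCC2(CCCCC)OCCO2
A2 | alternative 1 | allyl (R)-9-(tert-butyldimethylsilyloxy)-15,15-(ethylenedioxy)-3,5,7-trioxoicosanoate | C=CCOC(=O)CC(=O)CC(=O)CC(=O)C[C@H](O[Si](C)(C)C(C)(C)C)CCCCCC1(CCCCC)OCCO1
A3 | alternative 2 | (R)-8-(3,5-dimethoxybenzyl)oxocan-2-one | O=C1CCCCC[C@H](Cc2cc(OC)cc(OC)c2)O1
A4 | alternative 2 | racemic 2-(3,5-dimethoxybenzyl)cycloheptan-1-one | O=C1CCCCCC1Cc1cc(OC)cc(OC)c1
A5 | alternative 3 | 2-pentyl-2-[(R)-7-[3,5-bis(benzyloxy)phenyl]-6-(tert-butyldimethylsilyloxy)heptyl]-1,3-dithiane | CCCCCC1(CCCCC[C@H](Cc2cc(OCc3ccccc3)cc(OCc3ccccc3)c2)O[Si](C)(C)C(C)(C)C)SCCCS1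
A6 | alternative 3 | (R)-{[1-(3,5-bis(benzyloxy)phenyl)-7-iodoheptan-2-yl]oxy}(tert-butyl)dimethylsilane | ICCCCC[C@H](Cc1cc(OCc2ccccc2)cc(OCc2ccccc2)c1)O[Si](C)(C)C(C)(C)C
A7 | alternative 3 | 1,3-dithiane | C1CSCSC1
A8 | alternative 3 | 1-bromopentane | CCCCCBr
A9 | alternative 3 | 2-pentyl-1,3-dithiane | CCCCCC1SCCCS1
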